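**Retrosynthetic overview**
- The C3'=C4' bond of the triene is cut by a vinylogous Horner–Wadsworth–Emmons disconnection into a core enal and a phosphonocrotonamide that already carries the bought aminocyclopentenone (C5N) ring.
- The enamide C2–N bond is cut to a core α-iodoenone and (2E,4R)-2,4-dimethyloct-2-enamide, whose stereocentre is bought as a bromo ester.
- The enone and the (E)-acrylate of the core come from ring-opening (E1cB) and Cope elimination of an epoxy-hydroindolone; this erases the tyrosine α-centre after it has controlled C4, C5 and C6.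
- The epoxy-hydroindolone comes from face-selective epoxidation of a hydroindolenone made by anodic dearomatisation of N-Boc-L-tyrosine (C4–O bond).
- Ring order: the carbocycle is the tyrosine arene; a temporary pyrrolidine ring closes in step 1 and opens in step 3; the epoxide closes in step 2.

Assumption: compounds 1, 13, 22 and 25 and all named reagents are purchasable; core atoms are numbered as in the target (C1 ketone, C2 nitrogen-bearing, C3, C4 carbinol, C5/C6 epoxide, chain C1'–C7').

**Step 1**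
Reactants: 1 N-(tert-butoxycarbonyl)-L-tyrosine
Product: 4 1-tert-butyl 2-methyl (2S,3aR,7aR)-3a-hydroxy-6-oxo-2,3,3a,6,7,7a-hexahydro-1H-indole-1,2-dicarboxylate, via spirolactone 2 (not isolated), via quinol ester 3 (not isolated)
Conditions: graphite (+) | Pt (−), undivided cell, constant current (5 mA cm−2, 2.2 F mol−1), Bu4NBF4 (0.1 M), 2,6-lutidine (1.1 equiv), MeCN–(CF3)2CHOH 9:1, 0 °C; then MeOH, NaHCO3, 23 °C
Reagents that add atoms: methanol, CO
Why: Proposed new method: two-electron anodic oxidation of the phenol to the phenoxonium ion is intercepted at the para carbon by the carboxylate to give the five-membered spirolactone (C4–O bond), NaHCO3/MeOH then opens the lactone to the quinol ester, and the carbamate N–H adds reversibly to the one enone arm that leaves CO2Me on the convex face of the cis-fused bicycle, so the L-tyrosine α-carbon fixes both ring-fusion centres as (3aR,7aR) under thermodynamic control; the closest known reaction types are the PhI(OAc)2-mediated spirolactonisation–methanolysis–aza-Michael cascade of N-carbamoyl tyrosines and the anodic dearomative spirolactonisation of 3-(4-hydroxyphenyl)propanoic acids, which have not been merged on this substrate.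

**Step 2**
Reactants: 4 hydroindolenone
Product: 5 1-tert-butyl 2-methyl (2S,3aS,4R,5S,7aR)-4,5-epoxy-3a-hydroxy-6-oxooctahydro-1H-indole-1,2-dicarboxylate (epoxide oxygen cis to the 3a-hydroxyl, trans to the pyrrolidine ring)
Conditions: t-BuOOH (5.5 M in decane, 1.5 equiv), DBU (1.0 equiv), CH2Cl2, 0 °C
Reagents that add atoms: tert-butyl hydroperoxide, CC(C)(C)OO
Why: Nucleophilic (Weitz–Scheffer) epoxidation of the remaining enone, in which the peroxide attacks from the convex face that carries the angular hydroxyl (anti to the pyrrolidine ring, helped by hydrogen bonding), sets both epoxide centres cis to the tertiary hydroxyl as in the target.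

**Step 3**
Reactants: 5 epoxy-hydroindolone
Product: 9 methyl (2S)-2-(dimethylamino)-3-[(1R,2S,6S)-2-hydroxy-5-oxo-7-oxabicyclo[4.1.0]hept-3-en-2-yl]propanoate, via ammonium trifluoroacetate 6 (not isolated), via N-methyl amine 7 (not isolated), via ammonium iodide 8 (not isolated)
Conditions: CF3CO2H–CH2Cl2 1:4, 0 °C, evaporate; then MeI (2.2 equiv), K2CO3, MeCN, 0 → 23 °C
Reagents that add atoms: iodomethane, CI
Why: Boc acidolysis, double N-methylation to the quaternary salt and spontaneous E1cB (retro-aza-Michael, Hofmann-type) elimination of the β-ammonio ketone regenerate the C2=C3 enone and leave a dimethylamino group on the former tyrosine α-carbon without touching a ring stereocentre.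

**Step 4**
Reactants: 9 dimethylamino ester
Product: 11 methyl (2E)-3-[(1R,2R,6S)-2-hydroxy-5-oxo-7-oxabicyclo[4.1.0]hept-3-en-2-yl]prop-2-enoate (same spatial arrangement as 9; the descriptor at C2 changes only because of CIP priorities), via N-oxide 10 (not isolated)
Conditions: mCPBA (1.05 equiv), CH2Cl2, −20 °C; then THF, 40 °C
Reagents that add atoms: none
Why: Amine oxidation followed by syn Cope elimination removes the nitrogen, erases the tyrosine α-stereocentre and gives the conjugated (E)-acrylate (C1'=C2') through the less congested five-membered transition state.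

**Step 5**
Reactants: 11 epoxyquinol acrylate
Product: 12 methyl (2E)-3-[(1R,2S,6S)-2-hydroxy-4-iodo-5-oxo-7-oxabicyclo[4.1.0]hept-3-en-2-yl]prop-2-enoate
Conditions: I2 (2.5 equiv), pyridine–CH2Cl2 1:1, 0 → 23 °C
Reagents that add atoms: iodine, II
Why: Johnson α-iodination (pyridine addition, iodination, elimination) is selective for the cyclic enone, because the β-substituted acyclic acrylate does not undergo the initial conjugate addition.

**Step 6**
Reactants: 13 methyl (2S)-3-bromo-2-methylpropanoate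
Product: 15 methyl (2R)-2-methylhexanoate, via organozinc bromide 14 (not isolated)
Conditions: Zn dust, I2 (5 mol%), DMA, 70 °C; then 1-iodopropane, Pd2(dba)3 (2 mol%), P(c-C5H9)3 (8 mol%), N-methylimidazole, THF–NMP, 80 °C
Reagents that add atoms: 1-iodopropane, CCCI
Why: Zinc insertion into the primary C–Br bond and palladium-catalysed alkyl–alkyl Negishi coupling add three carbons without touching the α-stereocentre, which is bought with the bromide (the descriptor changes from S to R only through CIP priorities).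

**Step 7**
Reactants: 15 methyl (2R)-2-methylhexanoate
Product: 17 ethyl (2E,4R)-2,4-dimethyloct-2-enoate, via aldehyde 16 (not isolated)
Conditions: i-Bu2AlH (1.05 equiv), CH2Cl2, −78 °C; then Ph3P=C(Me)CO2Et, −78 → 23 °C
Reagents that add atoms: ethyl 2-(triphenylphosphoranylidene)propanoate, CCOC(=O)C(C)=P(c1ccccc1)(c1ccccc1)c1ccccc1
Why: Partial ester reduction and in situ Wittig olefination with the stabilised ylide give the (E)-trisubstituted enoate without isolating the epimerisable α-branched aldehyde.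

**Step 8**
Reactants: 17 ethyl (2E,4R)-2,4-dimethyloct-2-enoate
Product: 18 (2E,4R)-2,4-dimethyloct-2-enamide
Conditions: AlMe3, NH4Cl, toluene, 0 → 50 °C
Reagents that add atoms: ammonium chloride, [NH4+].[Cl-]
Why: Aluminium amide aminolysis of the ester (Weinreb amidation) gives the primary amide and leaves the remote γ-stereocentre untouched.

**Step 9**
Reactants: 12 iodoenone; 18 (2E,4R)-2,4-dimethyloct-2-enamide
Product: 19 methyl (2E)-3-[(1R,2S,6S)-4-{[(2E,4R)-2,4-dimethyloct-2-enoyl]amino}-2-hydroxy-5-oxo-7-oxabicyclo[4.1.0]hept-3-en-2-yl]prop-2-enoate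
Conditions: CuI (10 mol%), MeNHCH2CH2NHMe (20 mol%), Cs2CO3, THF, 50 °C
Reagents that add atoms: none
Why: Copper-catalysed Goldberg-type amidation of the vinyl iodide with an achiral diamine ligand forms the C2–N enamide bond without moving the double bond.

**Step 10**
Reactants: 19 amido ester
Product: 20 (2E,4R)-N-{2,5-dihydroxy-2-[(1E)-3-hydroxyprop-1-en-1-yl]-7-oxabicyclo[4.1.0]hept-3-en-4-yl}-2,4-dimethyloct-2-enamide (C1, C2 and C6 arranged as in 19; C5 carbinol as an epimer mixture)
Conditions: i-Bu2AlH (6 equiv), CH2Cl2–THF, −78 °C; aq. KNaC4H4O6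
Reagents that add atoms: none
Why: Hydride 1,2-reduction takes the acrylate ester to the allylic alcohol and unavoidably also reduces the ring ketone (its new centre is removed in the next step), while the N-deprotonated amide and the epoxide are inert at −78 °C.

**Step 11**
Reactants: 20 triol
Product: 21 (2E,4R)-N-{(1R,2S,6S)-2-hydroxy-5-oxo-2-[(1E)-3-oxoprop-1-en-1-yl]-7-oxabicyclo[4.1.0]hept-3-en-4-yl}-2,4-dimethyloct-2-enamide
Conditions: Dess–Martin periodinane (3 equiv), NaHCO3, CH2Cl2, 0 → 23 °C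
Reagents that add atoms: none
Why: Dess–Martin oxidation restores the ring ketone and converts the primary allylic alcohol into the enal, while the tertiary C4 alcohol cannot be oxidised.

**Step 12**
Reactants: 22 cyclopentane-1,3-dione
Product: 23 2-(hydroxyimino)cyclopentane-1,3-dione
Conditions: NaNO2, aq. HCl, 0 °C
Reagents that add atoms: sodium nitrite, [Na+].[O-]N=O
Why: Nitrosation of the enolised 1,3-dione at C2 gives the 2-oxime.

**Step 13**
Reactants: 23 2-(hydroxyimino)cyclopentane-1,3-dione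
Product: 24 2-amino-3-hydroxycyclopent-2-en-1-one hydrochloride
Conditions: H2 (1 atm), Pd/C (10 wt% Pd), HCl, EtOH, 23 °C
Reagents that add atoms: hydrogen chloride, Cl
Why: Catalytic hydrogenation reduces the oxime to the amine, which is trapped as the hydrochloride to stop self-condensation.

**Step 14**
Reactants: 25 ethyl (2E)-4-(diethoxyphosphoryl)but-2-enoate
Product: 26 (2E)-4-(diethoxyphosphoryl)but-2-enoic acid
Conditions: LiOH (1.05 equiv), THF–H2O, 0 °C; then aq. HCl to pH 2
Reagents that add atoms: lithium hydroxide, [Li+].[OH-]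
Why: Saponification cleaves only the carboxylic ester, because the diethyl phosphonate is stable to LiOH at 0 °C.

**Step 15**
Reactants: 26 (2E)-4-(diethoxyphosphoryl)but-2-enoic acid; 24 2-amino-3-hydroxycyclopent-2-en-1-one hydrochloride
Product: 28 diethyl {(2E)-4-[(2-hydroxy-5-oxocyclopent-1-en-1-yl)amino]-4-oxobut-2-en-1-yl}phosphonate, via mixed anhydride 27 (not isolated)
Conditions: i-BuOCOCl, N-methylmorpholine, THF, −15 °C; then 24, N-methylmorpholine, −15 → 23 °C
Reagents that add atoms: none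
Why: Mixed carbonic anhydride activation gives N-acylation of the aminocyclopentenone (amide coupling).

**Step 16**
Reactants: 21 keto-enal; 28 phosphonocrotonamide
Product: 29 (2E,4R)-N-[(1R,2S,6S)-2-hydroxy-2-{(1E,3E,5E)-7-[(2-hydroxy-5-oxocyclopent-1-en-1-yl)amino]-7-oxohepta-1,3,5-trien-1-yl}-5-oxo-7-oxabicyclo[4.1.0]hept-3-en-4-yl]-2,4-dimethyloct-2-enamide
Conditions: 28 (2 equiv), LiN(SiMe3)2 (6 equiv), THF, −78 °C; then 21 (pretreated with LiN(SiMe3)2, 1 equiv), −78 → −20 °C; aq. NaH2PO4
Reagents that add atoms: none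
Why: Vinylogous Horner–Wadsworth–Emmons olefination of the aldehyde (far more electrophilic than the amidate-deactivated ring ketone) forms the C3'=C4' bond with E selectivity and completes the triene.

**Compound list**
1 | N-(tert-butoxycarbonyl)-L-tyrosine | CC(C)(C)OC(=O)N[C@@H](Cc1ccc(O)cc1)C(=O)O | starting material
2 | tert-butyl [(3S)-2,8-dioxo-1-oxaspiro[4.5]deca-6,9-dien-3-yl]carbamate (spirolactone, not isolated) | CC(C)(C)OC(=O)N[C@H]1CC2(C=CC(=O)C=C2)OC1=O | intermediate
3 | methyl (2S)-2-[(tert-butoxycarbonyl)amino]-3-(1-hydroxy-4-oxocyclohexa-2,5-dien-1-yl)propanoate (quinol ester, not isolated) | CC(C)(C)OC(=O)N[C@@H](CC1(O)C=CC(=O)C=C1)C(=O)OC | intermediate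
4 | 1-tert-butyl 2-methyl (2S,3aR,7aR)-3a-hydroxy-6-oxo-2,3,3a,6,7,7a-hexahydro-1H-indole-1,2-dicarboxylate | CC(C)(C)OC(=O)N1[C@H](C(=O)OC)C[C@@]2(O)C=CC(=O)C[C@@H]12 | intermediate
5 | 1-tert-butyl 2-methyl (2S,3aS,4R,5S,7aR)-4,5-epoxy-3a-hydroxy-6-oxooctahydro-1H-indole-1,2-dicarboxylate | CC(C)(C)OC(=O)N1[C@H](C(=O)OC)C[C@@]2(O)[C@@H]3O[C@@H]3C(=O)C[C@@H]12 | intermediate
6 | secondary ammonium trifluoroacetate of N-deprotected 5 (not isolated) | [O-]C(=O)C(F)(F)F.[NH2+]1[C@H](C(=O)OC)C[C@@]2(O)[C@@H]3O[C@@H]3C(=O)C[C@@H]12 | intermediate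
7 | N-methyl tertiary amine of the epoxy-hydroindolone (not isolated) | CN1[C@H](C(=O)OC)C[C@@]2(O)[C@@H]3O[C@@H]3C(=O)C[C@@H]12 | intermediate
8 | N,N-dimethyl quaternary ammonium iodide of the epoxy-hydroindolone (not isolated) | [I-].C[N+]1(C)[C@H](C(=O)OC)C[C@@]2(O)[C@@H]3O[C@@H]3C(=O)C[C@@H]12 | intermediate
9 | methyl (2S)-2-(dimethylamino)-3-[(1R,2S,6S)-2-hydroxy-5-oxo-7-oxabicyclo[4.1.0]hept-3-en-2-yl]propanoate | C1=C[C@@](O)(C[C@H](N(C)C)C(=O)OC)[C@@H]2O[C@@H]2C1=O | intermediate
10 | N-oxide of 9 (not isolated) | C1=C[C@@](O)(C[C@H]([N+](C)(C)[O-])C(=O)OC)[C@@H]2O[C@@H]2C1=O | intermediate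
11 | methyl (2E)-3-[(1R,2R,6S)-2-hydroxy-5-oxo-7-oxabicyclo[4.1.0]hept-3-en-2-yl]prop-2-enoate (hydroxyl cis to epoxide oxygen) | C1=C[C@@](O)(/C=C/C(=O)OC)[C@@H]2O[C@@H]2C1=O | intermediate
12 | methyl (2E)-3-[(1R,2S,6S)-2-hydroxy-4-iodo-5-oxo-7-oxabicyclo[4.1.0]hept-3-en-2-yl]prop-2-enoate | IC1=C[C@@](O)(/C=C/C(=O)OC)[C@@H]2O[C@@H]2C1=O | intermediate
13 | methyl (2S)-3-bromo-2-methylpropanoate | BrC[C@@H](C)C(=O)OC | starting material
14 | [(2S)-3-methoxy-2-methyl-3-oxopropyl]zinc bromide (not isolated) | Br[Zn]C[C@@H](C)C(=O)OC | intermediate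
15 | methyl (2R)-2-methylhexanoate | CCCC[C@@H](C)C(=O)OC | intermediate
16 | (2R)-2-methylhexanal (not isolated) | CCCC[C@@H](C)C=O | intermediate
17 | ethyl (2E,4R)-2,4-dimethyloct-2-enoate | CCCC[C@@H](C)/C=C(\C)C(=O)OCC | intermediate
18 | (2E,4R)-2,4-dimethyloct-2-enamide | CCCC[C@@H](C)/C=C(\C)C(N)=O | intermediate
19 | methyl (2E)-3-[(1R,2S,6S)-4-{[(2E,4R)-2,4-dimethyloct-2-enoyl]amino}-2-hydroxy-5-oxo-7-oxabicyclo[4.1.0]hept-3-en-2-yl]prop-2-enoate | CCCC[C@@H](C)/C=C(\C)C(=O)NC1=C[C@@](O)(/C=C/C(=O)OC)[C@@H]2O[C@@H]2C1=O | intermediate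
20 | (2E,4R)-N-{2,5-dihydroxy-2-[(1E)-3-hydroxyprop-1-en-1-yl]-7-oxabicyclo[4.1.0]hept-3-en-4-yl}-2,4-dimethyloct-2-enamide (C5 epimer mixture) | CCCC[C@@H](C)/C=C(\C)C(=O)NC1=C[C@@](O)(/C=C/CO)[C@@H]2O[C@@H]2C1O | intermediate
21 | (2E,4R)-N-{(1R,2S,6S)-2-hydroxy-5-oxo-2-[(1E)-3-oxoprop-1-en-1-yl]-7-oxabicyclo[4.1.0]hept-3-en-4-yl}-2,4-dimethyloct-2-enamide | CCCC[C@@H](C)/C=C(\C)C(=O)NC1=C[C@@](O)(/C=C/C=O)[C@@H]2O[C@@H]2C1=O | intermediate
22 | cyclopentane-1,3-dione | O=C1CCC(=O)C1 | starting material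
23 | 2-(hydroxyimino)cyclopentane-1,3-dione | ON=C1C(=O)CCC1=O | intermediate
24 | 2-amino-3-hydroxycyclopent-2-en-1-one hydrochloride | Cl.NC1=C(O)CCC1=O | intermediate
25 | ethyl (2E)-4-(diethoxyphosphoryl)but-2-enoate (triethyl 4-phosphonocrotonate) | CCOC(=O)/C=C/CP(=O)(OCC)OCC | starting material
26 | (2E)-4-(diethoxyphosphoryl)but-2-enoic acid | OC(=O)/C=C/CP(=O)(OCC)OCC | intermediate
27 | isobutyl carbonic (2E)-4-(diethoxyphosphoryl)but-2-enoic anhydride (not isolated) | CC(C)COC(=O)OC(=O)/C=C/CP(=O)(OCC)OCC | intermediate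
28 | diethyl {(2E)-4-[(2-hydroxy-5-oxocyclopent-1-en-1-yl)amino]-4-oxobut-2-en-1-yl}phosphonate | CCOP(=O)(C/C=C/C(=O)NC1=C(O)CCC1=O)OCC | intermediate
29 | (2E,4R)-N-[(1R,2S,6S)-2-hydroxy-2-{(1E,3E,5E)-7-[(2-hydroxy-5-oxocyclopent-1-en-1-yl)amino]-7-oxohepta-1,3,5-trien-1-yl}-5-oxo-7-oxabicyclo[4.1.0]hept-3-en-4-yl]-2,4-dimethyloct-2-enamide | CCCC[C@@H](C)/C=C(\C)C(=O)NC1=C[C@@](O)(/C=C/C=C/C=C/C(=O)NC2=C(O)CCC2=O)[C@@H]2O[C@@H]2C1=O | target

**Totals**
Total step count: 16. Longest linear sequence: 9 steps (steps 1, 2, 3, 4, 5, 9, 10, 11, 16).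

**Steps most likely to fail and their fallbacks**

Step 1 (the proposed new anodic cascade). At the electrode, phenoxyl radical coupling or solvent capture may compete with spirolactonisation. The fallback sets out from 1 and uses known chemistry: a stoichiometric trivalent-iodine oxidant, PhI(OAc)2 in MeOH at 0 °C, dearomatises 1 by ligand coupling on iodine rather than by electron transfer, and spirolactone 2 is isolated. A separate treatment with NaHCO3 in MeOH then opens 2 to quinol ester 3 and closes it to 4, where the route is rejoined. This fallback passes only through listed compounds and makes no new compound (F0).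

Step 9 (copper-catalysed amidation of the base-sensitive iodo-epoxyquinol). If the primary amide couples poorly or the substrate degrades, the nitrogen and the acyl group are introduced separately. Setting out from 12, coupling with benzophenone imine (Pd2(dba)3, Xantphos, Cs2CO3, dioxane, 60 °C) gives methyl (2E)-3-{(1R,2S,6S)-4-[(diphenylmethylidene)amino]-2-hydroxy-5-oxo-7-oxabicyclo[4.1.0]hept-3-en-2-yl}prop-2-enoate F1. Mild hydrolysis (aqueous citric acid, THF) releases methyl (2E)-3-[(1R,2S,6S)-4-amino-2-hydroxy-5-oxo-7-oxabicyclo[4.1.0]hept-3-en-2-yl]prop-2-enoate F2. In parallel, ester 17 is saponified (LiOH, THF–MeOH–H2O) to (2E,4R)-2,4-dimethyloct-2-enoic acid F3 and converted with oxalyl chloride and catalytic DMF into (2E,4R)-2,4-dimethyloct-2-enoyl chloride F4. Acylation of F2 with F4 in pyridine–CH2Cl2 at 0 °C returns to the route at 19.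

Step 16 (olefination with the polyanion of 28 on the base-sensitive core). If the trianion is unreactive or the core does not survive LiN(SiMe3)2, the triene is closed at C5'=C6' under amine-base conditions instead. Setting out from 21, two-carbon homologation with the neutral stabilised ylide Ph3P=CHCHO (toluene, 50 °C) gives (2E,4R)-N-{(1R,2S,6S)-2-hydroxy-5-oxo-2-[(1E,3E)-5-oxopenta-1,3-dien-1-yl]-7-oxabicyclo[4.1.0]hept-3-en-4-yl}-2,4-dimethyloct-2-enamide F5. Amine 24 is acylated with purchased diethylphosphonoacetic acid (mixed anhydride, as in step 15) to diethyl {2-[(2-hydroxy-5-oxocyclopent-1-en-1-yl)amino]-2-oxoethyl}phosphonate F6. Masamune–Roush olefination of F5 with F6 (LiCl, i-Pr2NEt, MeCN, 23 °C) returns to the route at 29.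

**Further compounds**
F0 | step 1 | none | none
F1 | step 9 | methyl (2E)-3-{(1R,2S,6S)-4-[(diphenylmethylidene)amino]-2-hydroxy-5-oxo-7-oxabicyclo[4.1.0]hept-3-en-2-yl}prop-2-enoate | C(c1ccccc1)(c1ccccc1)=NC1=C[C@@](O)(/C=C/C(=O)OC)[C@@H]2O[C@@H]2C1=O
F2 | step 9 | methyl (2E)-3-[(1R,2S,6S)-4-amino-2-hydroxy-5-oxo-7-oxabicyclo[4.1.0]hept-3-en-2-yl]prop-2-enoate | NC1=C[C@@](O)(/C=C/C(=O)OC)[C@@H]2O[C@@H]2C1=O
F3 | step 9 | (2E,4R)-2,4-dimethyloct-2-enoic acid | CCCC[C@@H](C)/C=C(\C)C(O)=O
F4 | step 9 | (2E,4R)-2,4-dimethyloct-2-enoyl chloride | CCCC[C@@H](C)/C=C(\C)C(Cl)=O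
F5 | step 16 | (2E,4R)-N-{(1R,2S,6S)-2-hydroxy-5-oxo-2-[(1E,3E)-5-oxopenta-1,3-dien-1-yl]-7-oxabicyclo[4.1.0]hept-3-en-4-yl}-2,4-dimethyloct-2-enamide | CCCC[C@@H](C)/C=C(\C)C(=O)NC1=C[C@@](O)(/C=C/C=C/C=O)[C@@H]2O[C@@H]2C1=O
F6 | step 16 | diethyl {2-[(2-hydroxy-5-oxocyclopent-1-en-1-yl)amino]-2-oxoethyl}phosphonate | CCOP(=O)(CC(=O)NC1=C(O)CCC1=O)OCC
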